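(The runs were computed for substances that don't exist; noise was put on by code.)

A neighbour flask, the same recipe and time but with 8.5 × 10⁻⁴ M of free catalyst, looks nearly like my flask with 0.50 mM. I asked whether 1.70 times the charge buys that many times the conversion.

- spring: left-handed substrate 0.10 M; right-handed substrate 0.10 M; solid reagent 0.15 M; free catalyst 0.50 mM; the very flask that is asked about, followed so far
- flask: left-handed substrate 0.10 M; solid reagent 0.150 M; free catalyst 0.50 mM; right-handed substrate 0.10 M; time 2.5 min

spring run (percent of the left-handed substrate and right-handed substrate together charged)

| time / s | left-handed substrate / % | right-handed substrate / % |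
|---|---|---|
| 10.0 | 49.2 | 50.1 |
| 25.0 | 47.8 | 48.9 |
| 50.0 | 47.3 | 49.1 |
| 80.0 | 46.5 | 48.8 |

(scatter of a reading: 0.3 percentage points)

- part of the left-handed substrate and right-handed substrate charged together that has reacted at 2.5 min
- excess of left-handed product over right-handed product in the product at 2.5 min
- excess of right-handed substrate over left-handed substrate among what is left of the two at 2.5 min

- free catalyst is single-handed; left-handed substrate and right-handed substrate are mirror images of each other, charged as a racemate, each of them at the stated concentration
- solid, in amounts per volume of the solution: solid reagent
- what was read earlier has a scatter of 0.3 percentage points, one standard deviation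
- at the start none of the solid reagent is in solution
- an excess is below zero if the other one leads

The spring run was my flask, followed so far. Adding both substrates, I read conversions of 0.700% at 10.0 s and 4.70% at 80.0 s. That span is 3.00 doublings of time.

gain = (4.70% − 0.700%) / 3.00 = 1.3 percentage points

This gain per doubling, the conversion won each time the clock doubles, is a reading, with a scatter of 0.2 points. From 80.0 s to 2.5 min my flask had 0.907 doublings left.

conversion = 4.70% + 1.3 points × 0.907 = 5.91%

The forecast differed from my reckoning: it gave a conversion of 6.3%, higher than mine, with eP 50% and eS 3.4%. It noted that “After a fast start the rate clearly slows”.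

I assumed that free catalyst wears out faster the more of it stands. The higher charge in the neighbour flask then acts like a longer clock, so it should add doublings, not multiply the conversion.

My flask gave a conversion of 6.94%, 1 point above my reckoning, with eP 41.0% and eS 3.06%.

    coupling partner + free catalyst + left-handed substrate → free catalyst + left-handed product (k = 170 M⁻² s⁻¹)
    coupling partner + free catalyst + right-handed substrate → free catalyst + right-handed product (k = 69.0 M⁻² s⁻¹)
    coupling partner ⇌ dormant form (K = 3.30, k = 0.00380 s⁻¹)
    solid reagent ⇌ coupling partner, rate k4*(cs4 - [coupling partner]) while solid is left; crystals form when [coupling partner] > cs4 (solubility = 42.0 mM, k = 0.210 s⁻¹)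
    2 free catalyst → spent catalyst (k = 75.0 M⁻¹ s⁻¹)

In my flask, the first half-life of free catalyst by the step that spends it was 13.3 s, far shorter than the 2.5 min asked about. At 2.50 min, spent catalyst stood at 91.8% of the charge and free catalyst at 8.16%.

For the neighbour flask, the charge ratio is worth 0.766 doublings, so the carried gain adds 1 point and gives 7.94%. The computed conversion there is 7.96%.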